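## The problem

The target is (−)-epiafzelechin 3-O-gallate joined from C4 to C6' of (−)-epicatechin 3-O-gallate. Unprimed locants refer to the upper flavan unit and primed locants to the lower one; ring B is the upper 4-hydroxyphenyl group and ring B' the lower 3,4-dihydroxyphenyl group.

The two flavans are held by one bond between the benzylic methine C4 and C6', the carbon between the C5' and C7' oxygens of lower ring A. A flavan C4 cation offered an intact flavan-3-ol prefers C8', so this connectivity has to be built in by construction.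

There are five stereocentres: C2 (R), C3 (R) and C4 (S) above, C2' (R) and C3' (R) below. Both heterocycles are 2,3-cis and the C4 aryl group is β, trans to the C3 oxygen. C2 and C3 can control C4, because their substituents both sit on the α face. The lower pair is insulated from the upper triad by an arene and needs reagent control.

Thirteen free phenols oxidise readily, the two galloyl esters do not survive organolithiums, hydrides or hydroxide, and the interflavan bond and the benzylic C–O bonds ionise in acid. The phenols therefore travel as benzyl ethers, the esters go on last, and the end game is a neutral hydrogenolysis.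

The enabling feature lies in lower ring A: C8a' (bearing O1') and C4a' (bearing C4') are adjacent, the C5' oxygen sits next to C4a', and both carbons are remote (para and meta) from C6'. This is the pattern left when a 3-alkoxyaryne takes up a carbonyl oxygen at its distal carbon and the carbonyl carbon at its proximal one. It also means lower ring A can still be a symmetrical 2,6-dioxygenated aryl group when the C4–C6' bond is made.

## Retrosynthesis

**25 to 22 and 23.** The thirteen O–benzyl bonds are cut first (25 from 24), then both ester C–O bonds (24 from diol 22 and acid 23). Late acylation is preferred because no ester would survive the organolithium, zirconium hydride, borane and fluoride steps. Both alcohols take the same acyl group, so one operation serves. The forward steps must acylate two hindered secondary alcohols and then remove the benzyl groups without acid or base.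

**22 back to 18.** The lower heterocycle is simplified by functional-group change: diol 22 from silyl ether 21, cis alcohol 21 from ketone 20, ketone 20 from trans alcohols 19, and 19 from chromene 18. This removes both lower stereocentres from the ring-forming event. It also passes through ketone 20, whose C2' is epimerisable, so the two C2' epimers from ring closure can converge in a dynamic kinetic reduction. Direct asymmetric hydration of 18 could not correct C2'. The forward steps need boron at C3' in the hydroboration and catalyst control over C2' and C3' in the reduction.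

**18 to 11 and 14 (key cut).** Three bonds are cut at once: C8a'–O1', C4a'–C4' and O1'–C2'. This removes the whole lower pyran ring and leaves a single flavan carrying an ortho-silylaryl triflate (11) and a C9 enal (14). Cutting C4–C6' between two finished flavans would face the C8' preference. Cutting only O1'–C2' or only C4a'–C4' would leave an ionisable benzylic ether to be made or kept under acid. The forward reaction must deliver the aldehyde oxygen to the aryne carbon remote from the flanking benzyloxy group, and must outrun 2:1 aryne adducts.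

**14 to 12 and 13.** The enal C=C bond is cut to aldehyde 12 and formyl ylide 13, a one-step E-selective homologation.

**11 back to 8.** The O–S bond is cut (11 from phenol 10), then the carbamate is restored (10 from 9), then the C–Si bond is cut (9 from carbamate 8). Carbamate-directed metalation is preferred to electrophilic halogenation because the upper ring A carries equally electron-rich C6 and C8 positions. Only the carbamate can single out the carbon between it and a benzyloxy group. The two candidate carbons are equivalent by rotation about the C4–aryl bond.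

**8 back to 6.** Two O–benzyl bonds and the O–carbamoyl bond are cut (8 from 7, 7 from triol 6). The para hydroxyl of 6 is the only one without the flavanyl group as ortho neighbour, and it is picked out by a bulky electrophile used in one equivalent. This is the softest point in the approach to the key step.

**6 to 4 and 5.** The C4–aryl bond is cut to the C4 ether 4 and phloroglucinol 5. A threefold-symmetric nucleophile can give only one regioisomer. A pre-differentiated phloroglucinol diether would reopen an ortho/para choice. The forward step must be 4β-selective, which the α-disposed C2 and C3 substituents secure.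

**4 back to 1.** The C4–O bond (4 from 3), the O–Si bond (3 from 2) and three O–benzyl bonds (2 from 1) are cut, ending at (−)-epiafzelechin 1. It supplies C2 and C3 and through them C4.

## Roads not taken

**Alternative 1:** The upper ring A is cut at C4a–C8a and unrolled into a 3,5-dioxohexanoate chain on C4 (keto ester A1). A base-mediated Claisen condensation closes a cyclohexanetrione that tautomerises to the phloroglucinol A2, with the C2–C3–C4 chain still open.

- Merits: C4 is bonded to the future C4a before ring A exists, so there is no interflavan regiochemistry to solve. The lower unit enters as a finished, enantiopure epicatechin derivative, so no C2' epimers arise. No scarce flavan-3-ol is needed.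
- Weak points: A1 needs the C2/C3/C4 triad built acyclically with the whole lower flavan on C4, a long asymmetric sequence before the key step. The β,δ-diketo ester can instead close by aldol condensation or lactonise to a hydroxypyrone. A2 is a free phloroglucinol whose three hydroxyls must still be told apart. The later O1–C2 closure at an ionisable 4-alkoxybenzylic carbon puts the less stable 2,3-cis arrangement at risk.
- Comparison: Alternative 1 is better in that the lower stereocentres are fixed from the start. The chosen plan sets against this an upper unit that brings three stereocentres from the chiral pool, a 4β-selective bond formation, and a much shorter route overall.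

**Alternative 2:** The cut is C4a'–C4'. In aryl ether A3 the para oxygen of a symmetric phloroglucinol adduct carries the C2'–C3'–C4' chain as a terminal epoxide. A Lewis acid makes the arene carbon ortho to that oxygen attack the epoxide terminus, giving A4 with the upper gallate in place and C3'–OH free.

- Merits: C2' and C3' are set before ring closure, so there is no epimer mixture and no redox correction. The symmetric arene gives the 4→6 linkage from either ortho carbon, as in the chosen plan. Only one acylation and the hydrogenolysis follow A4, against six steps after the chosen key step.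
- Weak points: Making A3 means etherifying a phenol with a secondary, doubly alkoxy-activated benzylic carbon with clean inversion, where ionisation and racemisation at C2' are likely. The same para-hydroxyl selection is still needed. The closure must be 6-endo at an unactivated primary carbon against 5-exo attack at C3'. The Lewis acid meets an ionisable C2'–O1' aryl ether, the acid-labile interflavan bond and a participating ester beside C4.
- Comparison: Alternative 2 is better in end-game economy and early stereodefinition. The chosen plan sets against this a ring closure under neutral fluoride conditions, an orientation fixed by aryne polarisation instead of an exo/endo contest, and a C2' that cannot be lost because it is set only at the end.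

**Alternative 3:** The cut is O1–C2 of the upper pyran. In A5 the ring A phenol opens a cis-epoxide at benzylic C2 with inversion, closing the 2,3-cis ring and unveiling C3–OH in A6, whose lower unit already carries the C3' silyl ether.

- Merits: One step gives the cis relationship and the free C3 hydroxyl. The lower unit is complete and enantiopure. The two carbinols are differentiated. No natural upper flavan is needed.
- Weak points: A5 needs the C4 diarylmethine attached to C6' of a finished epicatechin unit, which is exactly where the C8' preference bites. It needs a Z-alkene epoxidised on the correct face relative to C4. It needs one ring A phenol freed selectively. Opening at the 4-alkoxybenzylic C2 has carbocation character, which erodes inversion and admits the 2,3-trans isomer.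
- Comparison: Alternative 3 is better in that A6 has all five stereocentres fixed. The chosen plan sets against this a 4→6 connectivity that follows from construction, an upper unit with no stereochemical risk, and a key ring closure that touches no existing stereocentre. The price is four redox steps to set C2' and C3'.

Key step: step 11

**Remarks before the steps**

- Remark 1: (−)-epiafzelechin 1 is taken as purchased material from natural-product suppliers.
- Remark 2: in step 14 the (R,R)-TsDPEN hand of the ruthenium catalyst is assumed to give the (2'R,3'R) alcohol, with the oxygen-bearing C2' taking the place of the aryl group of an aryl ketone in the transfer-hydrogenation transition state. The hand should be confirmed on a monomeric flavan-3-one model and the mirror-image catalyst used if the model reads otherwise.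
- Shorthand: "U" is the (2R,3R)-5,7-bis(benzyloxy)-2-[4-(benzyloxy)phenyl]-3-(tert-butyldimethylsilyloxy)chroman-4-yl group, bonded through C4 with the bond β, trans to the C3 silyloxy group.

## Route

Step 1
Reactants: 1 (−)-epiafzelechin
Product: 2 (2R,3R)-5,7-bis(benzyloxy)-2-[4-(benzyloxy)phenyl]chroman-3-ol
Conditions: BnBr (3.3 equiv), K2CO3, DMF, 0 °C to rt, argon
Reagents that add atoms: benzyl bromide, BrCc1ccccc1
Why: Williamson etherification; carbonate ionises the three phenols but not the C3 alcohol, and low temperature under argon guards against base-induced C2 epimerisation of the free 4-hydroxyphenyl flavan.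

Step 2
Reactants: 2 tri-O-benzylepiafzelechin
Product: 3 (2R,3R)-5,7-bis(benzyloxy)-2-[4-(benzyloxy)phenyl]-3-(tert-butyldimethylsilyloxy)chromane
Conditions: TBSCl, imidazole, DMF, rt to 40 °C
Reagents that add atoms: tert-butyldimethylsilyl chloride, CC(C)(C)[Si](C)(C)Cl
Why: Imidazole-promoted silylation of the only free hydroxyl; the alkyl TBS ether should tolerate cold Lewis acid, organolithium, zirconium hydride, CsF and borane and comes off just before acylation.

Step 3
Reactants: 3 silyl ether
Product: 4 the 4β-(2-ethoxyethoxy) derivative of 3 (C4 ether trans to the C3 silyloxy group)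
Conditions: DDQ (2 equiv), 2-ethoxyethanol (5 equiv), CH2Cl2, rt
Reagents that add atoms: 2-ethoxyethanol, CCOCCO
Why: DDQ benzylic oxidation; hydride abstraction at C4 gives the cation stabilised by ring A, which the alcohol traps from the β face, as is standard for C4 activation of benzylated flavan-3-ols.

Step 4
Reactants: 4 C4 ether; 5 phloroglucinol (8 equiv)
Product: 6 2-U-benzene-1,3,5-triol
Conditions: BF3·OEt2 (1.2 equiv), THF/CH2Cl2, −40 to 0 °C
Reagents that add atoms: none
Why: Friedel–Crafts alkylation through the re-formed C4 cation; the nucleophile enters anti to the α-oriented C3 silyloxy and C2 aryl groups, which sets C4 as 4β (3,4-trans). The threefold symmetry of 5 allows one regioisomer only and its excess suppresses double alkylation.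

Step 5
Reactants: 6 triol
Product: 7 3,5-dihydroxy-4-U-phenyl N,N-diethylcarbamate
Conditions: Et2NCOCl (1.05 equiv), K2CO3 (1.2 equiv), MeCN, 40 °C
Reagents that add atoms: N,N-diethylcarbamoyl chloride, CCN(CC)C(=O)Cl
Why: O-carbamoylation; the para hydroxyl is the least hindered and the most acidic, while the two ortho hydroxyls are shielded by the flavanyl group, so one equivalent of a bulky, slow electrophile should select it.

Step 6
Reactants: 7 para-carbamate
Product: 8 3,5-bis(benzyloxy)-4-U-phenyl N,N-diethylcarbamate
Conditions: BnBr (3 equiv), K2CO3, Bu4NI (cat.), DMF, 50 °C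
Reagents that add atoms: benzyl bromide, BrCc1ccccc1
Why: Williamson etherification of the two remaining phenols; the diethylcarbamate is inert to carbonate and cannot migrate.

Step 7
Reactants: 8 dibenzyl carbamate
Product: 9 3,5-bis(benzyloxy)-2-(trimethylsilyl)-4-U-phenyl N,N-diethylcarbamate
Conditions: s-BuLi (1.3 equiv), TMEDA, THF, −78 °C; then TMSCl, −78 °C to rt
Reagents that add atoms: chlorotrimethylsilane, C[Si](C)(C)Cl
Why: Directed ortho metalation; the O-carbamate is the strongest director present and the carbon between it and a benzyloxy group is doubly activated. The two such carbons are equivalent by rotation about the C4–aryl bond, and at −78 °C silylation precedes anionic ortho-Fries rearrangement.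

Step 8
Reactants: 9 silyl carbamate
Product: 10 3,5-bis(benzyloxy)-2-(trimethylsilyl)-4-U-phenol
Conditions: Cp2Zr(H)Cl (3 equiv), THF, rt; then H2O
Reagents that add atoms: none
Why: Reductive cleavage of an aryl O-carbamate by the Schwartz reagent (hydrozirconation of the carbamate carbonyl, collapse to a zirconium phenoxide); the neutral conditions spare the aryl–silicon bond, the benzyl ethers and the TBS ether.

Step 9
Reactants: 10 silyl phenol
Product: 11 3,5-bis(benzyloxy)-2-(trimethylsilyl)-4-U-phenyl trifluoromethanesulfonate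
Conditions: Tf2O (1.3 equiv), pyridine, CH2Cl2, −20 to 0 °C
Reagents that add atoms: trifluoromethanesulfonic anhydride, O=S(=O)(OS(=O)(=O)C(F)(F)F)C(F)(F)F
Why: O-triflation of a phenol under buffered conditions, which avoids protodesilylation of the electron-rich arylsilane and gives a Kobayashi-type aryne precursor.

Step 10
Reactants: 12 3,4-bis(benzyloxy)benzaldehyde; 13 (triphenylphosphoranylidene)acetaldehyde
Product: 14 (E)-3-[3,4-bis(benzyloxy)phenyl]prop-2-enal
Conditions: toluene, 80 °C
Reagents that add atoms: none
Why: Wittig olefination with a stabilised formyl ylide, E-selective; the aryl aldehyde is consumed before the less electrophilic enal product can be homologated again.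

Step 11
Reactants: 11 silyl triflate; 14 enal (3 equiv)
Product: 18 6'-U-5',7'-bis(benzyloxy)-2'-[3,4-bis(benzyloxy)phenyl]-2'H-chromene (both C2' epimers), via aryne 15 (not isolated), via benzoxete 16 (not isolated), via ortho-quinone methide 17 (not isolated)
Conditions: CsF (3 equiv), MeCN/THF (3:1), rt to 40 °C
Reagents that add atoms: none
Why: Fluoride attacks silicon of 11 and the aryl anion expels triflate to give aryne 15; the carbonyl oxygen of 14 adds to the aryne carbon remote from the flanking benzyloxy group (future C8a'), and the aryl anion developing next to that benzyloxy group (future C4a') closes on the carbonyl carbon, a formal [2+2] cycloaddition giving benzoxete 16. Retro-4π electrocyclic opening of 16 gives ortho-quinone methide 17, a 1-oxatriene extended by the styrenyl double bond. Thermal disrotatory oxa-6π electrocyclisation then forms O1'–C2' and closes the six-membered lower pyran ring by a pericyclic bond formation, restoring the aromaticity of lower ring A. The closest known reaction type is the annulation of fluoride-generated arynes with α,β-unsaturated aldehydes to 2H-chromenes. The new stereocentre C2' forms in the electrocyclisation with no nearby element to bias it, so both epimers are expected and are carried on deliberately. The selectivity needed is the orientation of aryne capture, secured by the inductive polarisation from the adjacent benzyloxy group (future C5' oxygen); because the aryl group is symmetric about the C4–C6' axis before the aryne forms, the 4→6 linkage results whichever meta carbon bore silicon. Excess aldehyde and gradual aryne release should keep 17 from meeting a second aryne, and the TBS ether, benzyl ethers and interflavan bond are inert to CsF.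

Step 12
Reactants: 18 chromene
Product: 19 2',3'-trans-6'-U-5',7'-bis(benzyloxy)-2'-[3,4-bis(benzyloxy)phenyl]chroman-3'-ol, the (2'R,3'S) and (2'S,3'R) isomers together
Conditions: BH3·THF, THF, 0 °C to rt; then NaOH aq, H2O2, 0 °C
Reagents that add atoms: hydrogen peroxide, OO
Why: Hydroboration–oxidation; boron goes to C3', distal to the electron-rich ring A and away from the peri benzyloxy group, and syn addition anti to the C2' aryl group gives the trans alcohol in each C2' series. These centres are provisional.

Step 13
Reactants: 19 trans alcohols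
Product: 20 6'-U-5',7'-bis(benzyloxy)-2'-[3,4-bis(benzyloxy)phenyl]chroman-3'-one (both C2' epimers)
Conditions: Dess–Martin periodinane, CH2Cl2, rt
Reagents that add atoms: none
Why: Dess–Martin oxidation of a secondary alcohol, mild and non-basic, as used to turn benzylated trans-flavan-3-ols into flavan-3-ones.

Step 14
Reactants: 20 flavan-3'-one
Product: 21 (2'R,3'R)-6'-U-5',7'-bis(benzyloxy)-2'-[3,4-bis(benzyloxy)phenyl]chroman-3'-ol (2',3'-cis)
Conditions: RuCl(p-cymene)[(R,R)-TsDPEN] (5 mol %), HCO2H/Et3N (5:2), DMF, 40 °C, argon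
Reagents that add atoms: none
Why: Noyori–Ikariya asymmetric transfer hydrogenation with dynamic kinetic resolution, as established for 2-arylcycloalkanones and 1-aryl-2-tetralones. C2' (α-aryl, α-aryloxy) epimerises through the enol in the amine–formate medium; the catalyst should reduce the 2'R ketone faster, delivering hydride anti to the C2' aryl group to set C3' as R and drain both epimers into the cis alcohol.

Step 15
Reactants: 21 cis alcohol
Product: 22 the diol obtained from 21 by replacing the C3 silyl ether by a free hydroxyl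
Conditions: Bu4NF, THF, rt to 40 °C
Reagents that add atoms: none
Why: Fluoride desilylation; it is placed before acylation, so no ester is exposed to the basic fluoride.

Step 16
Reactants: 22 diol; 23 3,4,5-tris(benzyloxy)benzoic acid (3 equiv)
Product: 24 the 3,3'-bis[3,4,5-tris(benzyloxy)benzoate] of 22
Conditions: DCC, DMAP, CH2Cl2, rt
Reagents that add atoms: none
Why: Steglich esterification; the acylpyridinium formed with DMAP acylates both hindered secondary alcohols without touching a stereocentre.

Step 17
Reactants: 24 trideca-O-benzyl bis-gallate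
Product: 25 (−)-epiafzelechin 3-O-gallate-(4β→6)-(−)-epicatechin 3-O-gallate
Conditions: H2 (1 atm), Pd(OH)2/C, THF/MeOH/H2O, rt
Reagents that add atoms: none
Why: Hydrogenolysis of thirteen benzyl ethers under neutral conditions, which spares the galloyl esters, the interflavan bond and all five stereocentres.

## Compound list

1 | (−)-epiafzelechin | O[C@@H]1Cc2c(O)cc(O)cc2O[C@@H]1c1ccc(O)cc1 | starting material
2 | (2R,3R)-5,7-bis(benzyloxy)-2-[4-(benzyloxy)phenyl]chroman-3-ol | O[C@@H]1Cc2c(OCc9ccccc9)cc(OCc9ccccc9)cc2O[C@@H]1c6ccc(OCc9ccccc9)cc6 | intermediate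
3 | 3-O-TBS ether of 2 | CC(C)(C)[Si](C)(C)O[C@@H]1Cc2c(OCc9ccccc9)cc(OCc9ccccc9)cc2O[C@@H]1c6ccc(OCc9ccccc9)cc6 | intermediate
4 | 4β-(2-ethoxyethoxy) derivative of 3 | CC(C)(C)[Si](C)(C)O[C@@H]1[C@@H](OCCOCC)c4c(OCc9ccccc9)cc(OCc9ccccc9)cc4O[C@@H]1c6ccc(OCc9ccccc9)cc6 | intermediate
5 | phloroglucinol | Oc1cc(O)cc(O)c1 | starting material
6 | 2-U-benzene-1,3,5-triol | CC(C)(C)[Si](C)(C)O[C@@H]1[C@@H](c2c(O)cc(O)cc2O)c4c(OCc9ccccc9)cc(OCc9ccccc9)cc4O[C@@H]1c6ccc(OCc9ccccc9)cc6 | intermediate
7 | 3,5-dihydroxy-4-U-phenyl N,N-diethylcarbamate | CC(C)(C)[Si](C)(C)O[C@@H]1[C@@H](c2c(O)cc(OC(=O)N(CC)CC)cc2O)c4c(OCc9ccccc9)cc(OCc9ccccc9)cc4O[C@@H]1c6ccc(OCc9ccccc9)cc6 | intermediate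
8 | 3,5-bis(benzyloxy)-4-U-phenyl N,N-diethylcarbamate | CC(C)(C)[Si](C)(C)O[C@@H]1[C@@H](c2c(OCc9ccccc9)cc(OC(=O)N(CC)CC)cc2OCc9ccccc9)c4c(OCc9ccccc9)cc(OCc9ccccc9)cc4O[C@@H]1c6ccc(OCc9ccccc9)cc6 | intermediate
9 | 3,5-bis(benzyloxy)-2-(trimethylsilyl)-4-U-phenyl N,N-diethylcarbamate | CC(C)(C)[Si](C)(C)O[C@@H]1[C@@H](c2c(OCc9ccccc9)cc(OC(=O)N(CC)CC)c([Si](C)(C)C)c2OCc9ccccc9)c4c(OCc9ccccc9)cc(OCc9ccccc9)cc4O[C@@H]1c6ccc(OCc9ccccc9)cc6 | intermediate
10 | 3,5-bis(benzyloxy)-2-(trimethylsilyl)-4-U-phenol | CC(C)(C)[Si](C)(C)O[C@@H]1[C@@H](c2c(OCc9ccccc9)cc(O)c([Si](C)(C)C)c2OCc9ccccc9)c4c(OCc9ccccc9)cc(OCc9ccccc9)cc4O[C@@H]1c6ccc(OCc9ccccc9)cc6 | intermediate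
11 | 3,5-bis(benzyloxy)-2-(trimethylsilyl)-4-U-phenyl trifluoromethanesulfonate | CC(C)(C)[Si](C)(C)O[C@@H]1[C@@H](c2c(OCc9ccccc9)cc(OS(=O)(=O)C(F)(F)F)c([Si](C)(C)C)c2OCc9ccccc9)c4c(OCc9ccccc9)cc(OCc9ccccc9)cc4O[C@@H]1c6ccc(OCc9ccccc9)cc6 | intermediate
12 | 3,4-bis(benzyloxy)benzaldehyde | O=Cc1ccc(OCc2ccccc2)c(OCc2ccccc2)c1 | starting material
13 | (triphenylphosphoranylidene)acetaldehyde | O=CC=P(c1ccccc1)(c1ccccc1)c1ccccc1 | starting material
14 | (E)-3-[3,4-bis(benzyloxy)phenyl]prop-2-enal | O=C/C=C/c1ccc(OCc2ccccc2)c(OCc2ccccc2)c1 | intermediate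
15 | 3,5-bis(benzyloxy)-4-U-1,2-didehydrobenzene (aryne) | CC(C)(C)[Si](C)(C)O[C@@H]1[C@@H](C2=C(OCc9ccccc9)C#CC=C2OCc9ccccc9)c4c(OCc9ccccc9)cc(OCc9ccccc9)cc4O[C@@H]1c6ccc(OCc9ccccc9)cc6 | intermediate (not isolated)
16 | 3,5-bis(benzyloxy)-4-U-2-{(E)-2-[3,4-bis(benzyloxy)phenyl]ethenyl}-2H-benzoxete | CC(C)(C)[Si](C)(C)O[C@@H]1[C@@H](c2c(OCc9ccccc9)cc3OC(/C=C/c7ccc(OCc9ccccc9)c(OCc9ccccc9)c7)c3c2OCc9ccccc9)c4c(OCc9ccccc9)cc(OCc9ccccc9)cc4O[C@@H]1c6ccc(OCc9ccccc9)cc6 | intermediate (not isolated)
17 | 6-{(E)-3-[3,4-bis(benzyloxy)phenyl]prop-2-enylidene}-3,5-bis(benzyloxy)-4-U-cyclohexa-2,4-dien-1-one (ortho-quinone methide) | CC(C)(C)[Si](C)(C)O[C@@H]1[C@@H](C2=C(OCc9ccccc9)C(=C/C=C/c7ccc(OCc9ccccc9)c(OCc9ccccc9)c7)C(=O)C=C2OCc9ccccc9)c4c(OCc9ccccc9)cc(OCc9ccccc9)cc4O[C@@H]1c6ccc(OCc9ccccc9)cc6 | intermediate (not isolated)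
18 | 6'-U-5',7'-bis(benzyloxy)-2'-[3,4-bis(benzyloxy)phenyl]-2'H-chromene, both C2' epimers | CC(C)(C)[Si](C)(C)O[C@@H]1[C@@H](c2c(OCc9ccccc9)cc3c(c2OCc9ccccc9)C=CC(c7ccc(OCc9ccccc9)c(OCc9ccccc9)c7)O3)c4c(OCc9ccccc9)cc(OCc9ccccc9)cc4O[C@@H]1c6ccc(OCc9ccccc9)cc6 | intermediate
19 | 2',3'-trans-6'-U-5',7'-bis(benzyloxy)-2'-[3,4-bis(benzyloxy)phenyl]chroman-3'-ol, (2'R,3'S) and (2'S,3'R) isomers together (lower centres left open in the SMILES) | CC(C)(C)[Si](C)(C)O[C@@H]1[C@@H](c2c(OCc9ccccc9)cc3c(c2OCc9ccccc9)CC(O)C(c7ccc(OCc9ccccc9)c(OCc9ccccc9)c7)O3)c4c(OCc9ccccc9)cc(OCc9ccccc9)cc4O[C@@H]1c6ccc(OCc9ccccc9)cc6 | intermediate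
20 | 6'-U-5',7'-bis(benzyloxy)-2'-[3,4-bis(benzyloxy)phenyl]chroman-3'-one, both C2' epimers | CC(C)(C)[Si](C)(C)O[C@@H]1[C@@H](c2c(OCc9ccccc9)cc3c(c2OCc9ccccc9)CC(=O)C(c7ccc(OCc9ccccc9)c(OCc9ccccc9)c7)O3)c4c(OCc9ccccc9)cc(OCc9ccccc9)cc4O[C@@H]1c6ccc(OCc9ccccc9)cc6 | intermediate
21 | (2'R,3'R)-6'-U-5',7'-bis(benzyloxy)-2'-[3,4-bis(benzyloxy)phenyl]chroman-3'-ol | CC(C)(C)[Si](C)(C)O[C@@H]1[C@@H](c2c(OCc9ccccc9)cc3c(c2OCc9ccccc9)C[C@@H](O)[C@@H](c7ccc(OCc9ccccc9)c(OCc9ccccc9)c7)O3)c4c(OCc9ccccc9)cc(OCc9ccccc9)cc4O[C@@H]1c6ccc(OCc9ccccc9)cc6 | intermediate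
22 | 3,3'-diol (21 with the C3 hydroxyl free) | O[C@@H]1[C@@H](c2c(OCc9ccccc9)cc3c(c2OCc9ccccc9)C[C@@H](O)[C@@H](c7ccc(OCc9ccccc9)c(OCc9ccccc9)c7)O3)c4c(OCc9ccccc9)cc(OCc9ccccc9)cc4O[C@@H]1c6ccc(OCc9ccccc9)cc6 | intermediate
23 | 3,4,5-tris(benzyloxy)benzoic acid | OC(=O)c1cc(OCc2ccccc2)c(OCc2ccccc2)c(OCc2ccccc2)c1 | starting material
24 | 3,3'-bis[3,4,5-tris(benzyloxy)benzoate] of 22 | O=C(O[C@@H]1[C@@H](c2c(OCc9ccccc9)cc3c(c2OCc9ccccc9)C[C@@H](OC(=O)c5cc(OCc9ccccc9)c(OCc9ccccc9)c(OCc9ccccc9)c5)[C@@H](c7ccc(OCc9ccccc9)c(OCc9ccccc9)c7)O3)c4c(OCc9ccccc9)cc(OCc9ccccc9)cc4O[C@@H]1c6ccc(OCc9ccccc9)cc6)c8cc(OCc9ccccc9)c(OCc9ccccc9)c(OCc9ccccc9)c8 | intermediate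
25 | (−)-epiafzelechin 3-O-gallate-(4β→6)-(−)-epicatechin 3-O-gallate | O=C(O[C@@H]1[C@@H](c2c(O)cc3c(c2O)C[C@@H](OC(=O)c2cc(O)c(O)c(O)c2)[C@@H](c2ccc(O)c(O)c2)O3)c2c(O)cc(O)cc2O[C@@H]1c1ccc(O)cc1)c1cc(O)c(O)c(O)c1 | target

## Step count and least certain steps

Total: 17 steps. Longest linear sequence: 16 steps (steps 1–9 and 11–17 from 1); the enal branch is one step (step 10).

**Step 11 (key step).** The aryne may be diverted before the enal captures it: by fluoride or adventitious water, by a second aryne adding to the quinone methide, or by capture with eroded orientation. The cause is that a weakly nucleophilic carbonyl oxygen must intercept a short-lived aryne on a hindered, lipophilic substrate. The fallback leaves the aryne and uses the phenol–enal chromene annulation. It sets out from 8: Cp2Zr(H)Cl cleaves the carbamate to 3,5-bis(benzyloxy)-4-U-phenol F1. F1 and 14 are heated with PhB(OH)2 and acetic acid in toluene, which should give the 2-phenyl-4H-1,3,2-benzodioxaborin F2 by ortho-C-hydroxyalkylation. F2 fragments on heating to the same quinone methide 17, which closes to 18, where the route is rejoined.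

**Step 5.** Site discrimination among the three phenols may be incomplete, with carbamoylation spreading to an ortho hydroxyl or going twice, because selectivity rests only on steric and acidity differences. The fallback uses a removable silyl placeholder that is more sensitive to size. It sets out from 6: TIPSCl and imidazole should give 3,5-dihydroxy-4-U-phenyl triisopropylsilyl ether F3. Benzylation (BnBr, K2CO3) gives the bis(benzyl) ether F4. Brief Bu4NF at 0 °C cleaves the aryl silyl ether ahead of the alkyl TBS ether to give F1. NaH and Et2NCOCl then return the route at 8.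

**Step 7.** Metalation may occur at unintended sites (benzylic ether deprotonation with Wittig rearrangement, the upper ring A positions), or the lithiated carbamate may undergo anionic ortho-Fries rearrangement, because the substrate carries five benzyl ethers and a strong base is used. The fallback replaces deprotonation by halogen–lithium exchange. It sets out from 8: Cp2Zr(H)Cl gives F1. NBS with catalytic i-Pr2NH at low temperature should brominate ortho to the free hydroxyl, giving 2-bromo-3,5-bis(benzyloxy)-4-U-phenol F5. HMDS converts F5 into its O-trimethylsilyl ether F6. n-BuLi at −78 °C triggers bromine–lithium exchange and retro-Brook migration to the lithium salt of 10, and Tf2O in the same flask returns the route at 11.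

**Step 14.** Epimerisation at C2' may be slower than reduction, or catalyst control may be weak or of the wrong sense on this bulky ketone, leaving cis alcohols of both C2' series. The fallback gives up convergence in one pass and uses substrate control with recycling. It sets out from 20: L-Selectride in THF at −78 °C reduces each epimer to its cis alcohol, giving 21 and its (2'S,3'S) diastereomer F7, which are separated by chromatography. F7 is re-oxidised with Dess–Martin periodinane to the 2'S epimer of 20, equilibrated with DBU to the mixture 20 and reduced again. The route is rejoined at 21.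

**Step 12.** Boron may leak to the benzylic C4', or hydroboration may stall on the hindered, trisubstituted-like alkene next to the peri benzyloxy group. The fallback reaches the ketone without boron. It sets out from 18: dimethyldioxirane in acetone at −20 °C gives the 3',4'-epoxide F8. ZnI2 then promotes a Meinwald rearrangement (ionisation at benzylic C4', 1,2-hydride shift from C3'), rejoining the route at 20.

## Further compounds

F1 | step 11 | 3,5-bis(benzyloxy)-4-U-phenol | CC(C)(C)[Si](C)(C)O[C@@H]1[C@@H](c2c(OCc9ccccc9)cc(O)cc2OCc9ccccc9)c4c(OCc9ccccc9)cc(OCc9ccccc9)cc4O[C@@H]1c6ccc(OCc9ccccc9)cc6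
F2 | step 11 | 5,7-bis(benzyloxy)-6-U-2-phenyl-4-{(E)-2-[3,4-bis(benzyloxy)phenyl]ethenyl}-4H-1,3,2-benzodioxaborin | CC(C)(C)[Si](C)(C)O[C@@H]1[C@@H](c2c(OCc9ccccc9)cc3OB(c5ccccc5)OC(/C=C/c7ccc(OCc9ccccc9)c(OCc9ccccc9)c7)c3c2OCc9ccccc9)c4c(OCc9ccccc9)cc(OCc9ccccc9)cc4O[C@@H]1c6ccc(OCc9ccccc9)cc6
F3 | step 5 | 3,5-dihydroxy-4-U-phenyl triisopropylsilyl ether | CC(C)(C)[Si](C)(C)O[C@@H]1[C@@H](c2c(O)cc(O[Si](C(C)C)(C(C)C)C(C)C)cc2O)c4c(OCc9ccccc9)cc(OCc9ccccc9)cc4O[C@@H]1c6ccc(OCc9ccccc9)cc6
F4 | step 5 | 3,5-bis(benzyloxy)-4-U-phenyl triisopropylsilyl ether | CC(C)(C)[Si](C)(C)O[C@@H]1[C@@H](c2c(OCc9ccccc9)cc(O[Si](C(C)C)(C(C)C)C(C)C)cc2OCc9ccccc9)c4c(OCc9ccccc9)cc(OCc9ccccc9)cc4O[C@@H]1c6ccc(OCc9ccccc9)cc6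
F5 | step 7 | 2-bromo-3,5-bis(benzyloxy)-4-U-phenol | CC(C)(C)[Si](C)(C)O[C@@H]1[C@@H](c2c(OCc9ccccc9)cc(O)c(Br)c2OCc9ccccc9)c4c(OCc9ccccc9)cc(OCc9ccccc9)cc4O[C@@H]1c6ccc(OCc9ccccc9)cc6
F6 | step 7 | 2-bromo-3,5-bis(benzyloxy)-4-U-phenyl trimethylsilyl ether | CC(C)(C)[Si](C)(C)O[C@@H]1[C@@H](c2c(OCc9ccccc9)cc(O[Si](C)(C)C)c(Br)c2OCc9ccccc9)c4c(OCc9ccccc9)cc(OCc9ccccc9)cc4O[C@@H]1c6ccc(OCc9ccccc9)cc6
F7 | step 14 | (2'S,3'S)-6'-U-5',7'-bis(benzyloxy)-2'-[3,4-bis(benzyloxy)phenyl]chroman-3'-ol | CC(C)(C)[Si](C)(C)O[C@@H]1[C@@H](c2c(OCc9ccccc9)cc3c(c2OCc9ccccc9)C[C@H](O)[C@H](c7ccc(OCc9ccccc9)c(OCc9ccccc9)c7)O3)c4c(OCc9ccccc9)cc(OCc9ccccc9)cc4O[C@@H]1c6ccc(OCc9ccccc9)cc6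
F8 | step 12 | 3',4'-epoxide of 18 (both C2' series) | CC(C)(C)[Si](C)(C)O[C@@H]1[C@@H](c2c(OCc9ccccc9)cc3c(c2OCc9ccccc9)C5OC5C(c7ccc(OCc9ccccc9)c(OCc9ccccc9)c7)O3)c4c(OCc9ccccc9)cc(OCc9ccccc9)cc4O[C@@H]1c6ccc(OCc9ccccc9)cc6
A1 | alternative 1 | methyl 3,5-dioxohexanoate chain on C4 of the open upper unit (Claisen precursor) | COC(=O)CC(=O)CC(=O)C[C@H](c2c(OCc9ccccc9)cc3c(c2OCc9ccccc9)C[C@@H](O[Si](C)(C)C(C)(C)C)[C@@H](c7ccc(OCc9ccccc9)c(OCc9ccccc9)c7)O3)[C@@H](O[Si](C)(C)C(C)(C)C)[C@@H](O[Si](CC)(CC)CC)c6ccc(OCc9ccccc9)cc6
A2 | alternative 1 | 2-substituted phloroglucinol with open C2–C3–C4 chain | Oc4cc(O)cc(O)c4[C@H](c2c(OCc9ccccc9)cc3c(c2OCc9ccccc9)C[C@@H](O[Si](C)(C)C(C)(C)C)[C@@H](c7ccc(OCc9ccccc9)c(OCc9ccccc9)c7)O3)[C@@H](O[Si](C)(C)C(C)(C)C)[C@@H](O[Si](CC)(CC)CC)c6ccc(OCc9ccccc9)cc6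
A3 | alternative 2 | aryl ether carrying the terminal epoxide (epoxy-arene precursor) | O=C(O[C@@H]1[C@@H](c2c(OCc9ccccc9)cc(O[C@H](c7ccc(OCc9ccccc9)c(OCc9ccccc9)c7)[C@H]5CO5)cc2OCc9ccccc9)c4c(OCc9ccccc9)cc(OCc9ccccc9)cc4O[C@@H]1c6ccc(OCc9ccccc9)cc6)c8cc(OCc9ccccc9)c(OCc9ccccc9)c(OCc9ccccc9)c8
A4 | alternative 2 | benzyl-protected dimer with upper gallate and free C3' hydroxyl | O=C(O[C@@H]1[C@@H](c2c(OCc9ccccc9)cc3c(c2OCc9ccccc9)C[C@@H](O)[C@@H](c7ccc(OCc9ccccc9)c(OCc9ccccc9)c7)O3)c4c(OCc9ccccc9)cc(OCc9ccccc9)cc4O[C@@H]1c6ccc(OCc9ccccc9)cc6)c8cc(OCc9ccccc9)c(OCc9ccccc9)c(OCc9ccccc9)c8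
A5 | alternative 3 | ring A phenol carrying the cis-epoxide (epoxy-phenol precursor) | Oc4cc(OCc9ccccc9)cc(OCc9ccccc9)c4[C@H](c2c(OCc9ccccc9)cc3c(c2OCc9ccccc9)C[C@@H](O[Si](C)(C)C(C)(C)C)[C@@H](c7ccc(OCc9ccccc9)c(OCc9ccccc9)c7)O3)[C@H]5O[C@H]5c6ccc(OCc9ccccc9)cc6
A6 | alternative 3 | benzyl-protected dimer with free C3 hydroxyl and C3' silyl ether | O[C@@H]1[C@@H](c2c(OCc9ccccc9)cc3c(c2OCc9ccccc9)C[C@@H](O[Si](C)(C)C(C)(C)C)[C@@H](c7ccc(OCc9ccccc9)c(OCc9ccccc9)c7)O3)c4c(OCc9ccccc9)cc(OCc9ccccc9)cc4O[C@@H]1c6ccc(OCc9ccccc9)cc6
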